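If the second isomer, the isomer of the product A and the target with what comes from it shared the products evenly, the second isomer would hold a third of them, and I took that even split as my zero.

| setting | eta | delta | flask |
|---|---|---|---|
| starting material | 0.46 M (fed, over 2.5 h) | 0.46 M (fed, over 2.5 h) | 0.46 M (fed, over 2.5 h) |
| coupling partner | 0.69 M | 0.69 M | 0.690 M |
| protic impurity | 0.12 M | 0.17 M | 0.230 M |
| remark | run made earlier; the fed solution adds 0.10 times the starting volume | run made earlier; the fed solution adds 0.10 times the starting volume | the fed solution adds 0.10 times the starting volume |
| time |  |  | 5.0 h |

| run | time / h | isomer of the product B / % | second isomer / % | starting material / % | isomer of the product A / % | over-reaction product / % | target / % |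
|---|---|---|---|---|---|---|---|
| eta | 1.50 | 0 | 12 | 29 | 9 | 0 | 9 |
| eta | 3.00 | 5 | 25 | 28 | 15 | 6 | 14 |
| eta | 5.00 | 2 | 35 | 11 | 20 | 17 | 9 |
| eta | 6.00 | 3 | 38 | 6 | 19 | 18 | 10 |
| delta | 1.50 | 0 | 11 | 34 | 9 | 6 | 7 |
| delta | 3.00 | 1 | 28 | 29 | 14 | 7 | 13 |
| delta | 5.00 | 3 | 36 | 8 | 19 | 15 | 9 |
| delta | 6.00 | 6 | 33 | 3 | 19 | 20 | 4 |

(scatter of a reading: 2 percentage points)

* the largest share of what was charged as starting material, at 5.0 h belongs to (isomer of the product B / target / isomer of the product A / starting material / second isomer / over-reaction product)
* the largest share itself, whichever of these holds it, in percent of the starting material charged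

My answer was to be the second isomer's share of the products, times what had become product in the flask. So I first asked what had to be known well. c(coupling partner) stood at 0.690 M in the flask as in both runs, so it needed no correction. At 5.00 h the products summed to 83.0% in eta and 82.0% in delta. A slip of 2 percentage points in the starting material left or in the missing balance moved my answer by 0.86 points, but the same slip in the share moved it by 1.6 points, which is more.

The isomer share, a selectivity, is the second isomer over the summed products, both runs pooled: 43.0%, higher than the even split. I took 9.50% as starting material left, and the runs' missing balance, scaled to c(protic impurity) = 0.230 M, gave 12.7%. My reckoning was therefore 33.5%, lower than the forecast's figure. The forecast named the second isomer at 34%, noting that the impurity “barely changes the product pattern”.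

The flask gave the second isomer at 36.0%. Quenched substrate held 6.57% and starting material 9.38%, and the isomer share turns what remains into 36.1%. The second isomer's lead over the isomer of the product A was 18 points, more than the whole of the quenched substrate.

    starting material + coupling partner → target (k = 0.0100 L mol⁻¹ min⁻¹)
    starting material + coupling partner → isomer of the product A (k = 0.00600 L mol⁻¹ min⁻¹)
    starting material + coupling partner → second isomer (k = 0.0120 L mol⁻¹ min⁻¹)
    target → over-reaction product (k = 0.00570 min⁻¹)
    starting material + protic impurity → quenched substrate (k = 0.00480 L mol⁻¹ min⁻¹)
    target ⇌ isomer of the product B (K = 0.360, k = 0.00350 min⁻¹)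

In the neighbour with 0.17 M of coupling partner, 55.3% starting material and 13.5% quenched substrate, the isomer share gives 13.4%. That flask computed 13.3%.

The runs are simulated for substances that don't exist; scatter was added.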